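The rate constants were drawn at random within sensible limits; no experiment stands behind them.

Whatever the feed does, each starting material I charge is at any moment still unfed, standing in the flask, or held in target or self-condensation product, so the row is a matter of shares.

    starting material + reagent + catalyst ⇌ target + catalyst, rate k1*[starting material]*[reagent]*[catalyst] forward; the back reaction follows from the equilibrium constant (K1 = 110 M⁻¹, k1 = 460 M⁻² s⁻¹)
    2 starting material → self-condensation product (k2 = 2.2 M⁻¹ s⁻¹)

| setting | teal | red | amber | green |
|---|---|---|---|---|
| starting material | 41 mM (fed, over 0.40 min) | 41 mM (fed, over 0.80 min) | 41 mM (fed, over 1.5 min) | 41 mM (fed, over 3.0 min) |
| reagent | 2.50 equiv | 2.50 equiv | 2.50 equiv | 2.50 equiv |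
| catalyst | 2 mol% | 2 mol% | 2 mol% | 2 mol% |
| time | 2.5 min | 2.5 min | 2.5 min | 2.5 min |
| remark | the fed solution adds 0.10 times the starting volume | the fed solution adds 0.10 times the starting volume | the fed solution adds 0.10 times the starting volume | the fed solution adds 0.10 times the starting volume |

- percentages count the starting material that a species holds: one self-condensation product counts as two
- where a step has two of a species, its rate is k times that concentration squared, and two are used at each turn
- every charge counts on the volume at the start, and the solution that is fed holds the whole dose
- percentages count the whole charge, also what has not yet gone in
- "hardly changes" means that all values lie within two and a half points (for a concentration: within two and a half percent of the largest)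
- run time (teal): 2.5 min

- amount of target at the end, in percent of the starting material charged for teal, red, amber, green, in this order
- how that number moves from the first to the last of them (rises, then falls / hardly changes / rises all the way / falls all the way / falls, then rises)

1. The catalyst comes back at each turn and the reagent is charged at 2.50 equiv, so I treat the target step as pseudo-first-order in starting material, with constant k1 × reagent × catalyst = 0.0387 s⁻¹. Self-condensation uses starting material at 2k2 × concentration squared, so the two draws meet at 8.79 mM. I call this the even concentration, the standing level of starting material at which both steps use it equally fast, with reagent and catalyst as charged. It lies 0.669 powers of ten below the charge. At a standing level c, the target's share is even/(even + c).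

2. In my estimate a steady feed holds the level where feed rate equals total use. At the even concentration the use is 0.679 mM s⁻¹, and the teal feed of 1.71 mM s⁻¹ is faster than that. The matching dosing time is 1.01 min. With x as level over even concentration, x(one + x) equals 2 × matching time / dosing time, and the share is one/(one + x). That gives 35.7 %, 46.2 %, 56.8 % and 68.5 % for teal, red, amber and green.

3. Objection: does the level have time to settle? Near the even concentration it settles in about 8.61 s, which is shorter than the teal feed, so I keep the estimate.

4. Objection: green is still feeding at 2.5 min. It has received 83.3 % of its charge, and part of that still stands, so my estimate of its target falls to 50.4 %.

5. Objection: the target step runs back. Equilibrium holds target at 11.3 times the standing starting material, so the net flow shrinks by target/(11.3 × level). Solving for the target gives my row: 33.0 %, 39.7 %, 43.4 %, 34.6 %. This charges the whole run with the back flow of the final amount of target, so I expect it to run low.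

6. The forecast gives 40 %, 45 %, 46 % and 38 %, rises, then falls, each above my figure for that flask, on the ground that “slower dosing helps by keeping the standing concentration low”.

7. The simulation gives 35.7 %, 40.1 %, 45.1 % and 40.4 %, rises, then falls, and the row turns at a dosing time of 2.1 min.

In teal, the forward target step alone uses starting material more slowly than self-condensation at 0.344 min, at 0.47 times its rate, and faster than self-condensation at 2.50 min, at 4.8 times its rate; this ratio is the even concentration over the standing level, with reagent and catalyst as they then stand, and half of teal's self-condensation turnover up to 2.5 min is done by 0.353 min. In amber at the end of the feed, 1.50 min, the same ratio, from 19.9 % of the starting material, 84.3 % of the reagent and 100 % of the catalyst in 1.10 times the starting volume, comes to 0.824.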